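(The data were computed with constants of no real substance; scatter was added.)

The vessel was closed, stirred and isothermal, and the winter run was the one run behind it.

- winter: free monomer 0.050 M; transfer agent 1.5 mM; protic impurity 0.025 M; initiator 1.8 mM; run made earlier
- flask: free monomer 0.050 M; transfer agent 1.50 mM; protic impurity 0.0250 M; initiator 1.2 mM; time 12 h

winter run (percent of the free monomer charged)

| time / h | monomer in chains / % | free monomer / % |
|---|---|---|
| 0.133 | 0 | 91 |
| 0.333 | 7 | 91 |
| 0.667 | 11 | 80 |
| 1.00 | 17 | 80 |
| 1.33 | 18 | 75 |
| 2.00 | 23 | 72 |
| 2.50 | 28 | 69 |

(readings scatter by 2 percentage points)

- the average divides the monomer in chains by the number of chains begun, living and dead together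
- the numbers in the tables scatter with a standard deviation of 2 percentage points
- the earlier runs do not show the number of chains; that part of a forecast is a guess
- no earlier run changes the charge of initiator; that part of a forecast is a guess

- average number of monomer units in a chain (chains begun, living or dead) at 12 h
- part of the free monomer that has reacted at 12 h

I read the recipes column against column: the winter run held more initiator than transfer agent, and the flask held less. My working hypothesis was that each initiator starts one living end and each transfer agent stops one. So I reckoned the balance, initiator charged less transfer agent charged: 0.300 mM in the winter run, but −0.300 mM in the flask.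

Then I read the winter free monomer as fraction left. Its negative logarithm rose at 0.223 h⁻¹ over the first hour and at 0.0986 h⁻¹ up to the last reading, so as read, within the scatter, the winter rate slowed but did not stop. A positive balance fits that reading without proving it. A negative balance made me expect chain growth to stop in the flask, with initiator as the limiting reagent of the pairing. My reckoning gave this sign and no conversion.

The forecast, “assuming rate is roughly proportional to initiator”, put dp, the average number of monomer units in a chain, at 8 (3.5 to 16) and c, the part of the free monomer reacted, at 42 % (28 % to 62 %).

The flask gave dp 6.54 and c 36.3 %. At 12.0 h it held 5.46 × 10⁻⁷ M of living end beside 63.7 % of its free monomer. The balance put the transfer agent left over at 0.300 mM, which is 20.0 % of its charge, and the flask held 20.5 %.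

    free monomer + initiator → living end + monomer in chains (k = 5.87 M⁻¹ min⁻¹)
    free monomer + living end → monomer in chains + living end, rate k2*[living end]*[free monomer] (k = 2.65 M⁻¹ min⁻¹)
    living end + transfer agent → dead chain (kL = 27.8 M⁻¹ min⁻¹)
    protic impurity + free monomer → quenched substrate (k = 0.0201 M⁻¹ min⁻¹)
    initiator → spent initiator (k = 0.00158 min⁻¹)

For the neighbour with 0.0048 M of initiator, the balance is 3.30 mM, so living ends should outlast the transfer agent. That flask held 0.00327 M of living end and 0 % of transfer agent, with c at 99.9 %.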